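**Strategy.** The ethane core is cut at two aryl–carbon bonds: C1–ring B and C2–ring C. Seen this way, C1–C2 is a vinyl group carrying one aryl group on each carbon, with ring A as the third substituent on stereocentre C1. One palladium-catalysed conjunctive coupling joins vinylboronic ester, the MOM-protected ring B aryllithium (aldehyde masked as dioxolane) and the ring C bromide: ring B shifts from boron to C1, ring C arrives on C2, C1 is set by the chiral ligand, and boron stays on C1. That boron is then exchanged for ring A with retention, and the styryl arm bearing ring D is made by olefination of the unmasked ring B aldehyde.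

Key step: step 4

Assumption: the antipode of the ferrocene bisphosphine is taken that delivers the (R)-boronate in the key step; both antipodes are available, so an opposite sense of induction is corrected by switching the ligand.

Design notes: no structural error was found; the (R)-boronate and the (S)-target have the same arrangement in space, and the descriptor changes only because boron ranks below carbon. Three points were tightened. KOTf is added in the key step, because bromide from the lithium exchange and from the electrophile would block the cationic palladium pathway. The MOM group is installed before a room-temperature acetalisation that spares it. The ring D phosphonate, which is not commercial, is made in three steps.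

**Step 1**
Reactants: 1 3-bromo-4-hydroxy-5-methoxybenzaldehyde (5-bromovanillin)
Product: 2 3-bromo-5-methoxy-4-(methoxymethoxy)benzaldehyde
Conditions: MOMCl, K2CO3, acetone, 0 °C → rt
Reagents that add atoms: chloromethyl methyl ether, COCCl
Why: Williamson-type O-alkylation of the acidic, para-formyl-activated phenoxide by the reactive α-chloro ether should be fast and leave the aldehyde untouched.

**Step 2**
Reactants: 2 3-bromo-5-methoxy-4-(methoxymethoxy)benzaldehyde
Product: 3 2-[3-bromo-5-methoxy-4-(methoxymethoxy)phenyl]-1,3-dioxolane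
Conditions: HOCH2CH2OH, HC(OEt)3, Bu4NBr3 (cat.), rt; NaHCO3 quench
Reagents that add atoms: ethylene glycol, OCCO
Why: Acid-catalysed acetalisation, driven by the orthoester as water scavenger and by the trace HBr released from the tribromide, runs at room temperature under conditions in which acid-labile ethers such as the aryl MOM group persist.

**Step 3**
Reactants: 4 4-bromobenzene-1,3-diol (4-bromoresorcinol)
Product: 5 1-bromo-2,4-bis(methoxymethoxy)benzene
Conditions: MOMCl (2.4 equiv), K2CO3, acetone, 0 °C → rt
Reagents that add atoms: chloromethyl methyl ether, COCCl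
Why: Double Williamson etherification of the two resorcinol phenoxides, with the aryl bromide inert to carbonate.

**Step 4**
Reactants: 3 2-[3-bromo-5-methoxy-4-(methoxymethoxy)phenyl]-1,3-dioxolane; 6 4,4,5,5-tetramethyl-2-vinyl-1,3,2-dioxaborolane (vinylboronic acid pinacol ester); 5 1-bromo-2,4-bis(methoxymethoxy)benzene
Product: 9 2-[(1R)-2-[2,4-bis(methoxymethoxy)phenyl]-1-[5-(1,3-dioxolan-2-yl)-3-methoxy-2-(methoxymethoxy)phenyl]ethyl]-4,4,5,5-tetramethyl-1,3,2-dioxaborolane, via ring B aryllithium 7 (not isolated), via lithium vinylboronate complex 8 (not isolated)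
Conditions: t-BuLi (2 equiv), THF, −78 °C; 6, −78 °C → rt; then 5, Pd(OAc)2 (2 mol%), MandyPhos [2,2′-bis(diphenylphosphino)-1,1′-bis(α-dimethylaminobenzyl)ferrocene, antipode giving (R)] (2.4 mol%), KOTf (2 equiv), THF, 60 °C
Reagents that add atoms: none
Why: Bromine–lithium exchange gives aryllithium 7, which adds to the empty orbital on boron of 6 to form the four-coordinate vinylboronate 8. Zerovalent palladium carrying the bisphosphine inserts into the C–Br bond of 5, KOTf strips bromide to leave a cationic divalent aryl–palladium species, and this binds the vinyl group of 8 and induces a 1,2-shift of ring B from boron to C1 anti to the metal, which ends on C2; reductive elimination then forms the C2–ring C bond and returns zerovalent palladium. The closest known reaction type is the enantioselective palladium-catalysed conjunctive cross-coupling of vinylboron ate complexes with aryl electrophiles, and no ring is closed. Stereocentre C1 is fixed in the metallate shift by the chiral ligand, which decides the alkene face that palladium occupies, and the antipode is chosen to give (R). The step needs the shift to beat direct transfer of ring B from boron to palladium, which would give a biaryl; the chelating wide-bite-angle ligand, the halide-free cationic metal and the fact that ring B is the only carbon group on boron able to migrate should secure this. Boron stays on C1 as the pinacol ester, and the MOM ethers and the dioxolane are inert to the organolithium at −78 °C and to the catalyst.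

**Step 5**
Reactants: 10 4-iodo-2-methoxyphenol
Product: 11 4-iodo-2-methoxy-1-(methoxymethoxy)benzene
Conditions: MOMCl, K2CO3, acetone, 0 °C → rt
Reagents that add atoms: chloromethyl methyl ether, COCCl
Why: Williamson etherification of the guaiacol phenoxide, with the aryl iodide unaffected.

**Step 6**
Reactants: 9 2-[(1R)-2-[2,4-bis(methoxymethoxy)phenyl]-1-[5-(1,3-dioxolan-2-yl)-3-methoxy-2-(methoxymethoxy)phenyl]ethyl]-4,4,5,5-tetramethyl-1,3,2-dioxaborolane; 11 4-iodo-2-methoxy-1-(methoxymethoxy)benzene
Product: 12 2-[3-[(1S)-2-[2,4-bis(methoxymethoxy)phenyl]-1-[3-methoxy-4-(methoxymethoxy)phenyl]ethyl]-5-methoxy-4-(methoxymethoxy)phenyl]-1,3-dioxolane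
Conditions: Pd(PPh3)4 (8 mol%), PPh3 (32 mol%), Ag2O (1.5 equiv), DME, 85 °C
Reagents that add atoms: none
Why: Suzuki–Miyaura coupling of a secondary benzylic pinacol boronate with an aryl iodide under Ag2O promotion and excess PPh3 is known to transfer the benzylic carbon to palladium with retention and to outrun β-hydride elimination, so ring A should take the place of boron at C1 and (R)-9 should become (S)-12 with unchanged spatial arrangement.

**Step 7**
Reactants: 12 2-[3-[(1S)-2-[2,4-bis(methoxymethoxy)phenyl]-1-[3-methoxy-4-(methoxymethoxy)phenyl]ethyl]-5-methoxy-4-(methoxymethoxy)phenyl]-1,3-dioxolane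
Product: 13 3-[(1S)-2-[2,4-bis(methoxymethoxy)phenyl]-1-[3-methoxy-4-(methoxymethoxy)phenyl]ethyl]-5-methoxy-4-(methoxymethoxy)benzaldehyde
Conditions: PPTS (cat.), acetone/H2O 9:1, rt → 40 °C
Reagents that add atoms: water, O
Why: Acetal hydrolysis of the aryl dioxolane, which ionises easily because the para-alkoxy group stabilises the oxocarbenium ion, should be far faster under pyridinium catalysis than cleavage of the aryl MOM ethers.

**Step 8**
Reactants: 14 5-(hydroxymethyl)benzene-1,3-diol (3,5-dihydroxybenzyl alcohol)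
Product: 15 [3,5-bis(methoxymethoxy)phenyl]methanol
Conditions: MOMCl (2.1 equiv), K2CO3, acetone, 0 °C → rt
Reagents that add atoms: chloromethyl methyl ether, COCCl
Why: Williamson etherification under carbonate conditions should alkylate only the two phenoxides, because K2CO3 does not deprotonate the benzylic alcohol.

**Step 9**
Reactants: 15 [3,5-bis(methoxymethoxy)phenyl]methanol
Product: 16 1-(bromomethyl)-3,5-bis(methoxymethoxy)benzene
Conditions: CBr4, PPh3, CH2Cl2, 0 °C
Reagents that add atoms: carbon tetrabromide, BrC(Br)(Br)Br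
Why: Appel bromination converts the primary benzylic alcohol into the bromide under neutral conditions that spare the MOM ethers.

**Step 10**
Reactants: 16 1-(bromomethyl)-3,5-bis(methoxymethoxy)benzene
Product: 17 diethyl [3,5-bis(methoxymethoxy)benzyl]phosphonate
Conditions: P(OEt)3 (neat), 120 °C
Reagents that add atoms: triethyl phosphite, CCOP(OCC)OCC
Why: Michaelis–Arbuzov reaction of the reactive benzylic bromide with the phosphite is driven by loss of volatile bromoethane.

**Step 11**
Reactants: 13 3-[(1S)-2-[2,4-bis(methoxymethoxy)phenyl]-1-[3-methoxy-4-(methoxymethoxy)phenyl]ethyl]-5-methoxy-4-(methoxymethoxy)benzaldehyde; 17 diethyl [3,5-bis(methoxymethoxy)benzyl]phosphonate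
Product: 18 hexakis(methoxymethyl) ether of the target, 1-[(1S)-2-[2,4-bis(methoxymethoxy)phenyl]-1-[3-methoxy-4-(methoxymethoxy)phenyl]ethyl]-5-[(E)-2-[3,5-bis(methoxymethoxy)phenyl]ethenyl]-3-methoxy-2-(methoxymethoxy)benzene
Conditions: 17, KOtBu, THF, 0 °C; then 13, 0 °C → rt
Reagents that add atoms: none
Why: Horner–Wadsworth–Emmons olefination of the non-enolisable aryl aldehyde with the benzylic phosphonate anion should give the E-stilbene, and the C1–H bond is far too weakly acidic to be touched by the alkoxide.

**Step 12**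
Reactants: 18 hexakis(methoxymethyl) ether of the target
Product: 19 4-[(2S)-2-[5-[(E)-2-(3,5-dihydroxyphenyl)ethenyl]-2-hydroxy-3-methoxyphenyl]-2-(4-hydroxy-3-methoxyphenyl)ethyl]benzene-1,3-diol (CNP0254096.1)
Conditions: HCl (3 M in MeOH), rt, argon, dark
Reagents that add atoms: none
Why: Acid-catalysed methanolysis of the six MOM acetals should release all phenols with formation of volatile dimethoxymethane, and the stereocentre, which carries no ionisable substituent, should not be affected.

**Compound list**
1 | 3-bromo-4-hydroxy-5-methoxybenzaldehyde (5-bromovanillin) | COc1cc(C=O)cc(Br)c1O | starting material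
2 | 3-bromo-5-methoxy-4-(methoxymethoxy)benzaldehyde | COCOc1c(Br)cc(C=O)cc1OC | intermediate
3 | 2-[3-bromo-5-methoxy-4-(methoxymethoxy)phenyl]-1,3-dioxolane | COCOc1c(Br)cc(C2OCCO2)cc1OC | intermediate
4 | 4-bromobenzene-1,3-diol (4-bromoresorcinol) | Oc1ccc(Br)c(O)c1 | starting material
5 | 1-bromo-2,4-bis(methoxymethoxy)benzene | COCOc1ccc(Br)c(OCOC)c1 | intermediate
6 | 4,4,5,5-tetramethyl-2-vinyl-1,3,2-dioxaborolane | C=CB1OC(C)(C)C(C)(C)O1 | starting material
7 | [5-(1,3-dioxolan-2-yl)-3-methoxy-2-(methoxymethoxy)phenyl]lithium | [Li]c1cc(C2OCCO2)cc(OC)c1OCOC | intermediate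
8 | lithium [5-(1,3-dioxolan-2-yl)-3-methoxy-2-(methoxymethoxy)phenyl](vinyl)(pinacolato)borate | [Li+].C=C[B-]1(OC(C)(C)C(C)(C)O1)c1cc(C2OCCO2)cc(OC)c1OCOC | intermediate
9 | 2-[(1R)-2-[2,4-bis(methoxymethoxy)phenyl]-1-[5-(1,3-dioxolan-2-yl)-3-methoxy-2-(methoxymethoxy)phenyl]ethyl]-4,4,5,5-tetramethyl-1,3,2-dioxaborolane | CC1(C)OB([C@H](Cc2ccc(OCOC)cc2OCOC)c2cc(C3OCCO3)cc(OC)c2OCOC)OC1(C)C | intermediate
10 | 4-iodo-2-methoxyphenol | COc1cc(I)ccc1O | starting material
11 | 4-iodo-2-methoxy-1-(methoxymethoxy)benzene | COCOc1ccc(I)cc1OC | intermediate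
12 | 2-[3-[(1S)-2-[2,4-bis(methoxymethoxy)phenyl]-1-[3-methoxy-4-(methoxymethoxy)phenyl]ethyl]-5-methoxy-4-(methoxymethoxy)phenyl]-1,3-dioxolane | COc1cc([C@H](Cc2ccc(OCOC)cc2OCOC)c2cc(C3OCCO3)cc(OC)c2OCOC)ccc1OCOC | intermediate
13 | 3-[(1S)-2-[2,4-bis(methoxymethoxy)phenyl]-1-[3-methoxy-4-(methoxymethoxy)phenyl]ethyl]-5-methoxy-4-(methoxymethoxy)benzaldehyde | COc1cc([C@H](Cc2ccc(OCOC)cc2OCOC)c2cc(C=O)cc(OC)c2OCOC)ccc1OCOC | intermediate
14 | 5-(hydroxymethyl)benzene-1,3-diol (3,5-dihydroxybenzyl alcohol) | OCc1cc(O)cc(O)c1 | starting material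
15 | [3,5-bis(methoxymethoxy)phenyl]methanol | COCOc1cc(CO)cc(OCOC)c1 | intermediate
16 | 1-(bromomethyl)-3,5-bis(methoxymethoxy)benzene | COCOc1cc(CBr)cc(OCOC)c1 | intermediate
17 | diethyl [3,5-bis(methoxymethoxy)benzyl]phosphonate | CCOP(=O)(Cc1cc(OCOC)cc(OCOC)c1)OCC | intermediate
18 | hexakis(methoxymethyl) ether of the target (S at C1, E alkene) | COc1cc([C@H](Cc2ccc(OCOC)cc2OCOC)c2cc(/C=C/c3cc(OCOC)cc(OCOC)c3)cc(OC)c2OCOC)ccc1OCOC | intermediate
19 | 4-[(2S)-2-[5-[(E)-2-(3,5-dihydroxyphenyl)ethenyl]-2-hydroxy-3-methoxyphenyl]-2-(4-hydroxy-3-methoxyphenyl)ethyl]benzene-1,3-diol | COc1cc([C@H](Cc2ccc(O)cc2O)c2cc(/C=C/c3cc(O)cc(O)c3)cc(OC)c2O)ccc1O | target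

**Step count.** Total: 12 steps. Longest linear sequence: 7 steps (1, 2, 4, 6, 7, 11, 12).

**Steps most likely to fail**

Step 4. Ring B may transfer directly from boron to palladium and give a biaryl instead of undergoing the metallate shift. Oxidative addition of the electron-rich bromide may be slow, and facial control may be poor with the ortho-substituted migrating ring. The fallback sets out from bromide 3 and comes back at boronate 9. Suzuki–Miyaura vinylation of 3 with 6 (Pd(dppf)Cl2, K2CO3, dioxane/H2O, 80 °C) should give the styrene 2-[3-ethenyl-5-methoxy-4-(methoxymethoxy)phenyl]-1,3-dioxolane F1. Enantioselective diboration of its terminal alkene (B2pin2, Pt(dba)3, TADDOL-derived phosphonite, THF, 60 °C) should set C1 by syn addition and give 2,2′-[(1R)-1-[5-(1,3-dioxolan-2-yl)-3-methoxy-2-(methoxymethoxy)phenyl]ethane-1,2-diyl]bis(4,4,5,5-tetramethyl-1,3,2-dioxaborolane) F2. Chemoselective Suzuki–Miyaura coupling of the primary C–B bond alone with bromide 5 (Pd(OAc)2, 2-dicyclohexylphosphino-2′,6′-diisopropoxybiphenyl, KOH, THF/H2O, 70 °C) should then leave the benzylic boronate in place and give 9.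

Step 6. β-Hydride elimination from the benzylic palladium intermediate may give a stilbene. Transmetalation of the hindered boronate may be slow, and configuration at C1 may be partly lost. The fallback sets out from 9 and 11 and comes back at 12 without a transition metal. Iodine–lithium exchange on 11 (t-BuLi, THF, −78 °C) should give [3-methoxy-4-(methoxymethoxy)phenyl]lithium F3. This is added to 9 to form lithium [(1R)-2-[2,4-bis(methoxymethoxy)phenyl]-1-[5-(1,3-dioxolan-2-yl)-3-methoxy-2-(methoxymethoxy)phenyl]ethyl][3-methoxy-4-(methoxymethoxy)phenyl](pinacolato)borate F4. N-Bromosuccinimide at −78 °C should brominate ring A ortho to boron and para to its methoxy group. C1 then shifts from boron to the ring carbon with retention, and loss of bromide and the boron group restores the arene to give 12.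

Step 12. Protonation of the electron-rich para-hydroxystyryl unit may lead to addition of methanol or of the resorcinol ring C, and the alkene may isomerise while six MOM groups are removed. The fallback sets out from aldehyde 13 and phosphonate 17 and comes back at 19; acid is used before the alkene exists and the last step uses fluoride. HCl/MeOH on 13, then aqueous work-up, should give 3-[(1S)-2-(2,4-dihydroxyphenyl)-1-(4-hydroxy-3-methoxyphenyl)ethyl]-4-hydroxy-5-methoxybenzaldehyde F5. Silylation (TBSCl, imidazole, DMF) should give 3-[(1S)-2-[2,4-bis(tert-butyldimethylsilyloxy)phenyl]-1-[4-(tert-butyldimethylsilyloxy)-3-methoxyphenyl]ethyl]-4-(tert-butyldimethylsilyloxy)-5-methoxybenzaldehyde F6. The same two operations on 17 should give diethyl (3,5-dihydroxybenzyl)phosphonate F7 and then diethyl [3,5-bis(tert-butyldimethylsilyloxy)benzyl]phosphonate F8. Horner–Wadsworth–Emmons olefination of F6 with F8 (NaH, THF, 0 °C) should give the hexakis(tert-butyldimethylsilyl) ether of 19 F9. Bu4NF buffered with AcOH in THF at 0 °C should then release 19.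

**Further compounds**
F1 | step 4 | 2-[3-ethenyl-5-methoxy-4-(methoxymethoxy)phenyl]-1,3-dioxolane | C=Cc1cc(C2OCCO2)cc(OC)c1OCOC
F2 | step 4 | 2,2′-[(1R)-1-[5-(1,3-dioxolan-2-yl)-3-methoxy-2-(methoxymethoxy)phenyl]ethane-1,2-diyl]bis(4,4,5,5-tetramethyl-1,3,2-dioxaborolane) | CC1(C)OB([C@H](CB2OC(C)(C)C(C)(C)O2)c2cc(C3OCCO3)cc(OC)c2OCOC)OC1(C)C
F3 | step 6 | [3-methoxy-4-(methoxymethoxy)phenyl]lithium | [Li]c1ccc(OCOC)c(OC)c1
F4 | step 6 | lithium [(1R)-2-[2,4-bis(methoxymethoxy)phenyl]-1-[5-(1,3-dioxolan-2-yl)-3-methoxy-2-(methoxymethoxy)phenyl]ethyl][3-methoxy-4-(methoxymethoxy)phenyl](pinacolato)borate | [Li+].COCOc1ccc([B-]2(OC(C)(C)C(C)(C)O2)[C@H](Cc2ccc(OCOC)cc2OCOC)c2cc(C3OCCO3)cc(OC)c2OCOC)cc1OC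
F5 | step 12 | 3-[(1S)-2-(2,4-dihydroxyphenyl)-1-(4-hydroxy-3-methoxyphenyl)ethyl]-4-hydroxy-5-methoxybenzaldehyde | COc1cc([C@H](Cc2ccc(O)cc2O)c2cc(C=O)cc(OC)c2O)ccc1O
F6 | step 12 | 3-[(1S)-2-[2,4-bis(tert-butyldimethylsilyloxy)phenyl]-1-[4-(tert-butyldimethylsilyloxy)-3-methoxyphenyl]ethyl]-4-(tert-butyldimethylsilyloxy)-5-methoxybenzaldehyde | COc1cc([C@H](Cc2ccc(O[Si](C)(C)C(C)(C)C)cc2O[Si](C)(C)C(C)(C)C)c2cc(C=O)cc(OC)c2O[Si](C)(C)C(C)(C)C)ccc1O[Si](C)(C)C(C)(C)C
F7 | step 12 | diethyl (3,5-dihydroxybenzyl)phosphonate | CCOP(=O)(Cc1cc(O)cc(O)c1)OCC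
F8 | step 12 | diethyl [3,5-bis(tert-butyldimethylsilyloxy)benzyl]phosphonate | CCOP(=O)(Cc1cc(O[Si](C)(C)C(C)(C)C)cc(O[Si](C)(C)C(C)(C)C)c1)OCC
F9 | step 12 | hexakis(tert-butyldimethylsilyl) ether of 19 (S at C1, E alkene) | COc1cc([C@H](Cc2ccc(O[Si](C)(C)C(C)(C)C)cc2O[Si](C)(C)C(C)(C)C)c2cc(/C=C/c3cc(O[Si](C)(C)C(C)(C)C)cc(O[Si](C)(C)C(C)(C)C)c3)cc(OC)c2O[Si](C)(C)C(C)(C)C)ccc1O[Si](C)(C)C(C)(C)C
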